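Working labels: O1, C2 (CH bearing the side chain), C3, C4 (CHBr), C5 (quaternary), C1′ (exocyclic CBr). The oxolane is opened at O1–C2 and C4–C5, giving a six-carbon (E)-geminal dibromide with the allylic chloride and a chiral-pool α-alkoxy methyl ketone. In one flask the lithium carbenoid of the dibromide adds to the ketone at the fully substituted C5 and NBS then closes the tertiary alcohol onto the E alkene, so the ring, C5, C2 and C1′ arise together. The step exploits the O1–C2–C1′(Br) bromoether motif and the O1–C5–C4(Br) array of the oxolane. C4 is later trimmed from CBr2 to CHBr, and the dioxolane becomes the bromovinyl group.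

Key step: step 5

Remark on the chemistry: the addition of carbenoid 10 to ketone 9 is taken to follow the non-chelated polar Felkin–Anh model, as expected for a lithium reagent in THF next to a dioxolane oxygen; the (S) ketone is chosen on that basis. Systematic names number the oxolane from the quaternary carbon, so working label C5 is position 2 in the names.

Step 1
Reactants: 1 dibromomethane; 2 prenyl bromide (1-bromo-3-methylbut-2-ene)
Product: 4 5,5-dibromo-2-methylpent-2-ene, via dibromomethyllithium 3 (not isolated)
Conditions: LiN(i-Pr)2, THF/Et2O, −95 °C; then 2, DMPU, −95 to −70 °C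
Reagents that add atoms: none
Why: Dibromomethane is deprotonated to the carbenoid LiCHBr2, which should be alkylated by the reactive primary allylic bromide in a direct SN2 displacement (carbenoid alkylation); no stereocentre is formed.

Step 2
Reactants: 4 5,5-dibromo-2-methylpent-2-ene
Product: 5 (E)-5,5-dibromo-2-methylpent-2-en-1-ol
Conditions: SeO2 (cat.), t-BuOOH, CH2Cl2, rt
Reagents that add atoms: tert-butyl hydroperoxide, CC(C)(C)OO
Why: Riley allylic oxidation (ene reaction, then [2,3]-sigmatropic shift) attacks the more substituted alkene terminus and, by the usual rule, the methyl group trans to the chain, so the E allylic alcohol should result.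

Step 3
Reactants: 5 (E)-5,5-dibromo-2-methylpent-2-en-1-ol
Product: 6 (E)-5,5-dibromo-1-chloro-2-methylpent-2-ene
Conditions: NCS, Me2S, CH2Cl2, −20 to 0 °C
Reagents that add atoms: N-chlorosuccinimide, O=C1CCC(=O)N1Cl
Why: Corey–Kim chlorination: chloride displaces the alkoxysulfonium group in a direct SN2 reaction, which should keep the E alkene and avoid allylic transposition.

Step 4
Reactants: 7 methyl (S)-2,2-dimethyl-1,3-dioxolane-4-carboxylate
Product: 9 (S)-1-(2,2-dimethyl-1,3-dioxolan-4-yl)ethan-1-one, via Weinreb amide 8 (not isolated)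
Conditions: MeNH(OMe)·HCl, MeMgCl (excess), THF, −20 to 0 °C
Reagents that add atoms: methylmagnesium chloride, C[Mg]Cl
Why: Magnesium amide aminolysis gives the Weinreb amide, whose chelated tetrahedral adduct with MeMgCl releases the methyl ketone only on work-up (Weinreb ketone synthesis), and the cold conditions should keep the α-alkoxy stereocentre from epimerising.

Step 5
Reactants: 6 (E)-5,5-dibromo-1-chloro-2-methylpent-2-ene; 9 (S)-1-(2,2-dimethyl-1,3-dioxolan-4-yl)ethan-1-one
Product: 13 (2S,5R)-3,3-dibromo-5-[(2R)-2-bromo-1-chloropropan-2-yl]-2-[(4S)-2,2-dimethyl-1,3-dioxolan-4-yl]-2-methyloxolane, via lithium carbenoid 10 (not isolated), via lithium alkoxide 11 (not isolated), via tertiary alcohol 12 (not isolated)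
Conditions: LiN(i-Pr)2, THF/Et2O, −105 °C; 9, −105 to −90 °C; AcOH; NBS, CH2Cl2, −78 to 0 °C
Reagents that add atoms: N-bromosuccinimide, O=C1CCC(=O)N1Br
Why: LiN(i-Pr)2 removes the acidic CHBr2 proton of 6 and the resulting 1,1-dibromoalkyllithium adds to the carbonyl of 9 to forge C4–C5 (closest known type: 1,2-addition of 1,1-dihaloalkyllithium carbenoids to ketones); after cold protonation NBS turns the E alkene of 12 into a bromonium ion that the tertiary hydroxyl opens at C2, forging O1–C2 (closest known type: bromoetherification of 4-alkenols). C5 is set by polar Felkin–Anh attack anti to the dioxolane C–O bond of the (S) ketone, which should give the (S) carbinol. The ring closes in the 5-exo mode and not 6-endo, because the chloromethyl group destabilises positive charge at the tertiary carbon and the hindered alcohol reaches the CH terminus more easily. Anti addition of O1 and Br across the E alkene fixes C2 and C1′ relative to each other, and a chair-like transition state should place the new C2 substituent trans to the bulky dioxolanyl group on C5 and cis to the methyl group. The step needs the carbenoid to be trapped before α-elimination or attack on its own allylic chloride, which is secured by −105 °C, by the E geometry that forbids five-membered closure onto the chloride and by prompt addition of the ketone; bromonium formation is unambiguous because only one alkene is present.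

Step 6
Reactants: 13 (2S,5R)-3,3-dibromo-5-[(2R)-2-bromo-1-chloropropan-2-yl]-2-[(4S)-2,2-dimethyl-1,3-dioxolan-4-yl]-2-methyloxolane
Product: 14 (2S,5R)-3,3-dibromo-5-[(2R)-2-bromo-1-chloropropan-2-yl]-2-methyloxolane-2-carbaldehyde
Conditions: H5IO6, EtOAc, rt
Reagents that add atoms: none
Why: Periodic acid hydrolyses the terminal acetonide and cleaves the liberated 1,2-diol (glycol cleavage) in one operation, and the aldehyde cannot epimerise because C5 carries no hydrogen.

Step 7
Reactants: 14 (2S,5R)-3,3-dibromo-5-[(2R)-2-bromo-1-chloropropan-2-yl]-2-methyloxolane-2-carbaldehyde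
Product: 15 (2S,3R,5R)-3-bromo-5-[(2R)-2-bromo-1-chloropropan-2-yl]-2-methyloxolane-2-carbaldehyde
Conditions: n-Bu3SnH (1.05 equiv), Et3B (cat.), air, toluene, −78 °C
Reagents that add atoms: none
Why: Tin hydride radical monodebromination of a geminal dibromide: the CBr2 bonds are the weakest C–Br bonds, and the α-bromo radical at C4 should take hydrogen on the face syn to the small formyl group and anti to the C5 methyl and the C2 side chain, leaving bromine cis to both (4R in working labels).

Step 8
Reactants: 15 (2S,3R,5R)-3-bromo-5-[(2R)-2-bromo-1-chloropropan-2-yl]-2-methyloxolane-2-carbaldehyde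
Product: 16 (2S,3R,5R)-3-bromo-2-[(E)-2-bromoethenyl]-5-[(2R)-2-bromo-1-chloropropan-2-yl]-2-methyloxolane
Conditions: CHBr3, CrCl2, THF/dioxane, 0 °C to rt
Reagents that add atoms: bromoform, BrC(Br)Br
Why: Takai olefination: the geminal dichromium reagent adds to the aldehyde and eliminates to give the E bromoalkene preferentially, while unactivated alkyl bromides and the alkyl chloride should be inert to CrCl2 at this temperature.

Compound list
1 | dibromomethane | BrCBr | starting material
2 | prenyl bromide (1-bromo-3-methylbut-2-ene) | CC(C)=CCBr | starting material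
3 | dibromomethyllithium | [Li]C(Br)Br | intermediate
4 | 5,5-dibromo-2-methylpent-2-ene | CC(C)=CCC(Br)Br | intermediate
5 | (E)-5,5-dibromo-2-methylpent-2-en-1-ol | OC/C(C)=C/CC(Br)Br | intermediate
6 | (E)-5,5-dibromo-1-chloro-2-methylpent-2-ene | ClC/C(C)=C/CC(Br)Br | intermediate
7 | methyl (S)-2,2-dimethyl-1,3-dioxolane-4-carboxylate | COC(=O)[C@@H]1COC(C)(C)O1 | starting material
8 | (S)-N-methoxy-N,2,2-trimethyl-1,3-dioxolane-4-carboxamide (Weinreb amide) | CON(C)C(=O)[C@@H]1COC(C)(C)O1 | intermediate
9 | (S)-1-(2,2-dimethyl-1,3-dioxolan-4-yl)ethan-1-one | CC(=O)[C@@H]1COC(C)(C)O1 | intermediate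
10 | [(3E)-1,1-dibromo-5-chloro-4-methylpent-3-en-1-yl]lithium | ClC/C(C)=C/CC(Br)(Br)[Li] | intermediate
11 | lithium (2S,5E)-3,3-dibromo-7-chloro-2-[(4S)-2,2-dimethyl-1,3-dioxolan-4-yl]-6-methylhept-5-en-2-olate | ClC/C(C)=C/CC(Br)(Br)[C@@](C)(O[Li])[C@@H]1COC(C)(C)O1 | intermediate
12 | (2S,5E)-3,3-dibromo-7-chloro-2-[(4S)-2,2-dimethyl-1,3-dioxolan-4-yl]-6-methylhept-5-en-2-ol | ClC/C(C)=C/CC(Br)(Br)[C@@](C)(O)[C@@H]1COC(C)(C)O1 | intermediate
13 | (2S,5R)-3,3-dibromo-5-[(2R)-2-bromo-1-chloropropan-2-yl]-2-[(4S)-2,2-dimethyl-1,3-dioxolan-4-yl]-2-methyloxolane | C[C@](Br)(CCl)[C@H]1CC(Br)(Br)[C@](C)([C@@H]2COC(C)(C)O2)O1 | intermediate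
14 | (2S,5R)-3,3-dibromo-5-[(2R)-2-bromo-1-chloropropan-2-yl]-2-methyloxolane-2-carbaldehyde | C[C@](Br)(CCl)[C@H]1CC(Br)(Br)[C@](C)(C=O)O1 | intermediate
15 | (2S,3R,5R)-3-bromo-5-[(2R)-2-bromo-1-chloropropan-2-yl]-2-methyloxolane-2-carbaldehyde | C[C@](Br)(CCl)[C@H]1C[C@@H](Br)[C@](C)(C=O)O1 | intermediate
16 | (2S,3R,5R)-3-bromo-2-[(E)-2-bromoethenyl]-5-[(2R)-2-bromo-1-chloropropan-2-yl]-2-methyloxolane | C[C@](Br)(CCl)[C@H]1C[C@@H](Br)[C@](C)(/C=C/Br)O1 | target

Total step count: 8.
Longest linear sequence: 7 steps (steps 1, 2, 3, 5, 6, 7 and 8, from 1 and 2 to 16).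

Steps most likely to fail

Step 5 carries the most risk. The basic carbenoid may enolise ketone 9 or decompose before it is trapped, and facial control may be incomplete both at the carbonyl (C5) and at the alkene (C2). The fallback sets out from 6 and 7 and replaces ketone addition by acylation followed by chelation-controlled methyl addition. Ester 7 is converted with MeNH(OMe)·HCl and i-PrMgCl into Weinreb amide 8, which is now isolated. Carbenoid 10, made from 6 as before, should acylate 8 through a stable chelated adduct to give (4E)-2,2-dibromo-6-chloro-1-[(4S)-2,2-dimethyl-1,3-dioxolan-4-yl]-5-methylhex-4-en-1-one F1. MeMgBr in CH2Cl2/Et2O at −78 °C should then add under chelation control through the α-oxygen; this delivers the same C5 configuration, because the incoming group and the resident group have changed places. Alcohol 12 is isolated, purified and cyclised separately with NBS or 2,4,4,6-tetrabromocyclohexa-2,5-dienone at low temperature, and the fallback comes back to the route at 13.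

Step 7 is next. The tin radical may also abstract the tertiary bromine, and the α-bromo radical at C4 may suffer 1,2-migration of the neighbouring formyl group before it is reduced. The fallback sets out from 14 and removes the migrating group before the radical step. The aldehyde is reduced with NaBH4/CeCl3·7H2O in MeOH at −40 °C to [(2S,5R)-3,3-dibromo-5-[(2R)-2-bromo-1-chloropropan-2-yl]-2-methyloxolan-2-yl]methanol F2. The geminal dibromide is then reduced by photoinduced electron transfer (fac-Ir(ppy)3, Hantzsch ester, i-Pr2NEt, MeCN, blue light), where the reduction potential rather than the bond strength singles out the CBr2 group. This should give [(2S,3R,5R)-3-bromo-5-[(2R)-2-bromo-1-chloropropan-2-yl]-2-methyloxolan-2-yl]methanol F3. Dess–Martin oxidation comes back to the route at 15.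

Step 8 is the third. Addition of the bulky dichromium reagent to the α-quaternary aldehyde may be slow and the E/Z control modest. The fallback sets out from 15 and separates alkene formation from C–Br formation. The silyl variant of the olefination (Me3SiCHBr2, CrCl2, THF) should give trimethyl[(E)-2-{(2S,3R,5R)-3-bromo-5-[(2R)-2-bromo-1-chloropropan-2-yl]-2-methyloxolan-2-yl}ethenyl]silane F4 with higher E selectivity. Ipso-bromodesilylation with NBS in MeCN/ClCH2CN, expected to proceed with retention of alkene geometry, comes back to the route at 16.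

Further compounds
F1 | step 5 | (4E)-2,2-dibromo-6-chloro-1-[(4S)-2,2-dimethyl-1,3-dioxolan-4-yl]-5-methylhex-4-en-1-one | ClC/C(C)=C/CC(Br)(Br)C(=O)[C@@H]1COC(C)(C)O1
F2 | step 7 | [(2S,5R)-3,3-dibromo-5-[(2R)-2-bromo-1-chloropropan-2-yl]-2-methyloxolan-2-yl]methanol | C[C@](Br)(CCl)[C@H]1CC(Br)(Br)[C@](C)(CO)O1
F3 | step 7 | [(2S,3R,5R)-3-bromo-5-[(2R)-2-bromo-1-chloropropan-2-yl]-2-methyloxolan-2-yl]methanol | C[C@](Br)(CCl)[C@H]1C[C@@H](Br)[C@](C)(CO)O1
F4 | step 8 | trimethyl[(E)-2-{(2S,3R,5R)-3-bromo-5-[(2R)-2-bromo-1-chloropropan-2-yl]-2-methyloxolan-2-yl}ethenyl]silane | C[C@](Br)(CCl)[C@H]1C[C@@H](Br)[C@](C)(/C=C/[Si](C)(C)C)O1
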